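**Retrosynthetic overview**
- Last operations: free the acid from its tert-butyl ester, make the C7 ketone by allylic oxidation of the Δ5 alkene, acetylate the C18 alcohol.
- Key disconnection C12–C13: the β-carbon of tert-butyl crotonate is turned into a configurationally defined boron nucleophile (a homoenolate equivalent) and joined to an alkenyl iodide carbon by a boronate 1,2-shift (Zweifel); the C11=C12 alkene is then hydrogenated.
- The alkenyl iodide comes from a C11 aldehyde (Takai), made by an exo Diels–Alder reaction of tiglic aldehyde with a 6,6-disubstituted 1-vinylcyclohexene; this sets C8, C9 and C10.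
- The diene comes from ethyl 2-oxocyclohexanecarboxylate: asymmetric methylation (C4), enol triflate, Stille vinylation.
- Ring order: ring A is bought; ring B is the only ring made (Diels–Alder).

Atom labels C1–C20 follow halimane numbering: ring A = C1–C5 and C10; ring B = C5–C10; side chain C11–C15 with C16 on C13; C17 on C8; C18 (oxygenated) and C19 on C4; C20 on C9.

Assumption: where a chiral catalyst, ligand or auxiliary is named as one antipode, that antipode is taken to give the drawn configuration; if a test shows the opposite sense, its mirror image is used.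

**Step 1**
Reactants: 1 ethyl 2-oxocyclohexane-1-carboxylate
Product: 2 ethyl (1R)-1-methyl-2-oxocyclohexane-1-carboxylate
Conditions: MeI (2 equiv), CsOH·H2O (1.5 equiv), N-(9-anthracenylmethyl)-O-allylcinchoninium or -cinchonidinium bromide (10 mol %, the pseudoenantiomer giving (R)-2), toluene, −40 °C
Reagents that add atoms: iodomethane, CI
Why: Enolate C-methylation under chiral phase-transfer (ion-pair) catalysis; the ammonium cation shields one enolate face, so methyl iodide enters the other and sets the C4 quaternary centre as R.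

**Step 2**
Reactants: 2 ethyl (1R)-1-methyl-2-oxocyclohexane-1-carboxylate
Product: 4 ethyl (1R)-1-methyl-2-[(trifluoromethanesulfonyl)oxy]cyclohex-2-ene-1-carboxylate, via potassium enolate 3 (not isolated)
Conditions: KN(SiMe3)2, THF, −78 °C; PhNTf2, −78 → 0 °C
Reagents that add atoms: N-phenylbis(trifluoromethanesulfonimide), O=S(=O)(N(c1ccccc1)S(=O)(=O)C(F)(F)F)C(F)(F)F
Why: The ketone can enolise only away from the quaternary C4, and the enolate is trapped on oxygen (enolate O-sulfonylation); C4 is untouched.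

**Step 3**
Reactants: 4 ethyl (1R)-1-methyl-2-[(trifluoromethanesulfonyl)oxy]cyclohex-2-ene-1-carboxylate
Product: 5 ethyl (1R)-2-ethenyl-1-methylcyclohex-2-ene-1-carboxylate
Conditions: tributyl(vinyl)stannane, Pd(PPh3)4 (5 mol %), LiCl (3 equiv), THF, 65 °C
Reagents that add atoms: tributyl(vinyl)stannane, C=C[Sn](CCCC)(CCCC)CCCC
Why: Stille coupling: oxidative addition of the alkenyl triflate to zerovalent palladium, transmetalation with the vinylstannane and reductive elimination give the semicyclic 1,3-diene.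

**Step 4**
Reactants: 5 ethyl (1R)-2-ethenyl-1-methylcyclohex-2-ene-1-carboxylate; 6 (2E)-2-methylbut-2-enal
Product: 7 ethyl (1R,4aR,5R,6S)-5-formyl-1,5,6-trimethyl-1,2,3,4,4a,5,6,7-octahydronaphthalene-1-carboxylate
Conditions: (R)-3,3-diphenyl-1-(2-methylphenyl)tetrahydro-1H,3H-pyrrolo[1,2-c][1,3,2]oxazaborole (20 mol %), (CF3SO2)2NH (18 mol %), CH2Cl2, −78 → −20 °C
Reagents that add atoms: none
Why: Lewis acid catalysed Diels–Alder reaction (ortho, exo): the CH2 terminus C7 bonds to the enal β-carbon C8 and C10 to the α-carbon C9; the E enal fixes C17 and C20 cis; the exo transition state, reported for α-methyl enals with 6,6-disubstituted 1-vinylcyclohexenes, puts the formyl group cis to H-10; the chiral oxazaborolidinium selects the enal face so that the diene reacts on the face of the C4 methyl, anti to the ester.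

**Step 5**
Reactants: 7 ethyl (1R,4aR,5R,6S)-5-formyl-1,5,6-trimethyl-1,2,3,4,4a,5,6,7-octahydronaphthalene-1-carboxylate
Product: 8 ethyl (1R,4aS,5R,6S)-5-[(E)-2-iodoethenyl]-1,5,6-trimethyl-1,2,3,4,4a,5,6,7-octahydronaphthalene-1-carboxylate
Conditions: CrCl2 (6 equiv), CHI3 (2 equiv), THF, 0 → 20 °C
Reagents that add atoms: iodoform, IC(I)I
Why: Takai olefination: the geminal dichromium species from CHI3 and CrCl2 adds to the hindered aldehyde and eliminates to the (E)-iodoalkene; ester and ring alkene do not react.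

**Step 6**
Reactants: 8 ethyl (1R,4aS,5R,6S)-5-[(E)-2-iodoethenyl]-1,5,6-trimethyl-1,2,3,4,4a,5,6,7-octahydronaphthalene-1-carboxylate
Product: 9 [(1R,4aS,5R,6S)-5-[(E)-2-iodoethenyl]-1,5,6-trimethyl-1,2,3,4,4a,5,6,7-octahydronaphthalen-1-yl]methanol
Conditions: i-Bu2AlH (3 equiv), CH2Cl2, −78 → 0 °C
Reagents that add atoms: none
Why: Hydride reduction of the ester to the C18 alcohol, which spares the alkenyl iodide; it is done here because an acetate would not survive step 8.

**Step 7**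
Reactants: 10 tert-butyl (2E)-but-2-enoate
Product: 11 tert-butyl (3S)-3-(4,4,5,5-tetramethyl-1,3,2-dioxaborolan-2-yl)butanoate
Conditions: B2pin2 (1.1 equiv), CuCl (3 mol %), NaOt-Bu (3 mol %), (S)-1-[(RP)-2-(diphenylphosphino)ferrocenyl]ethyldicyclohexylphosphine (3 mol %), MeOH (2 equiv), THF, 20 °C
Reagents that add atoms: bis(pinacolato)diboron, CC1(C)OB(OC1(C)C)B1OC(C)(C)C(C)(C)O1
Why: Copper-catalysed asymmetric conjugate borylation: the chiral boryl copper adds to one face of the β-carbon and methanol protonates the enolate, so the electrophilic β-carbon becomes a configurationally stable nucleophile (homoenolate equivalent) of S configuration.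

**Step 8 (key step)**
Reactants: 9 [(1R,4aS,5R,6S)-5-[(E)-2-iodoethenyl]-1,5,6-trimethyl-1,2,3,4,4a,5,6,7-octahydronaphthalen-1-yl]methanol; 11 tert-butyl (3S)-3-(4,4,5,5-tetramethyl-1,3,2-dioxaborolan-2-yl)butanoate
Product: 15 tert-butyl (3S,4Z)-5-[(1S,2S,5R,8aS)-5-(hydroxymethyl)-1,2,5-trimethyl-1,2,3,5,6,7,8,8a-octahydronaphthalen-1-yl]-3-methylpent-4-enoate, via dilithiated alkenyllithium alkoxide 12 (not isolated), via lithium alkenyl boronate complex 13 (not isolated), via β-iodoalkyl boronic ester 14 (not isolated)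
Conditions: t-BuLi (3.1 equiv), Et2O/THF, −78 °C; 11 (1.2 equiv), −78 → 0 °C; I2 (1.3 equiv), MeOH, −78 °C; NaOMe, MeOH, −78 → 20 °C
Reagents that add atoms: none
Why: Zweifel olefination used as a homoenolate coupling: the alkenyllithium adds to boron faster than to the tert-butyl ester, iodine makes C12 electrophilic, C13 migrates from boron to C12 with retention (1,2-metallate shift) and methoxide-induced anti elimination gives the alkene, so the former β-carbon of the crotonate is joined as a nucleophile to a former C–I carbon with the C13 configuration of step 7 unchanged.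

**Step 9**
Reactants: 15 tert-butyl (3S,4Z)-5-[(1S,2S,5R,8aS)-5-(hydroxymethyl)-1,2,5-trimethyl-1,2,3,5,6,7,8,8a-octahydronaphthalen-1-yl]-3-methylpent-4-enoate
Product: 16 tert-butyl (3R)-5-[(1R,2S,5R,8aS)-5-(hydroxymethyl)-1,2,5-trimethyl-1,2,3,5,6,7,8,8a-octahydronaphthalen-1-yl]-3-methylpentanoate
Conditions: H2 (4 atm), RhCl(PPh3)3 (10 mol %), benzene/EtOH, 25 °C
Reagents that add atoms: none
Why: Homogeneous hydrogenation: RhCl(PPh3)3 reduces the cis-disubstituted side-chain alkene but neither reduces nor shifts the trisubstituted C5=C6 alkene next to the quaternary C4; no stereocentre is touched (descriptors change by priority only).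

**Step 10**
Reactants: 16 tert-butyl (3R)-5-[(1R,2S,5R,8aS)-5-(hydroxymethyl)-1,2,5-trimethyl-1,2,3,5,6,7,8,8a-octahydronaphthalen-1-yl]-3-methylpentanoate
Product: 17 tert-butyl (3R)-5-[(1R,2S,5R,8aS)-5-(acetoxymethyl)-1,2,5-trimethyl-1,2,3,5,6,7,8,8a-octahydronaphthalen-1-yl]-3-methylpentanoate
Conditions: Ac2O, pyridine, DMAP (cat.), CH2Cl2, 20 °C
Reagents that add atoms: acetic anhydride, CC(=O)OC(C)=O
Why: Nucleophile-catalysed O-acylation of the primary neopentyl alcohol.

**Step 11**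
Reactants: 17 tert-butyl (3R)-5-[(1R,2S,5R,8aS)-5-(acetoxymethyl)-1,2,5-trimethyl-1,2,3,5,6,7,8,8a-octahydronaphthalen-1-yl]-3-methylpentanoate
Product: 18 tert-butyl (3R)-5-[(1S,2R,5R,8aS)-5-(acetoxymethyl)-1,2,5-trimethyl-3-oxo-1,2,3,5,6,7,8,8a-octahydronaphthalen-1-yl]-3-methylpentanoate
Conditions: t-BuOOH (70% aq., 5 equiv), Rh2(C6H10NO)4 [dirhodium tetrakis(caprolactamate)] (1 mol %), ClCH2CH2Cl, 40 °C
Reagents that add atoms: tert-butyl hydroperoxide, CC(C)(C)OO
Why: Allylic C–H oxidation of the kind used to make 7-oxo-Δ5 steroids: tert-butylperoxyl radicals attack the only allylic methylene (C7) and the peroxide collapses to the enone; the 8-methyl stays equatorial, which is also the stable epimer.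

**Step 12**
Reactants: 18 tert-butyl (3R)-5-[(1S,2R,5R,8aS)-5-(acetoxymethyl)-1,2,5-trimethyl-3-oxo-1,2,3,5,6,7,8,8a-octahydronaphthalen-1-yl]-3-methylpentanoate
Product: 19 (3R)-5-[(1S,2R,5R,8aS)-5-(acetoxymethyl)-1,2,5-trimethyl-3-oxo-1,2,3,5,6,7,8,8a-octahydronaphthalen-1-yl]-3-methylpentanoic acid
Conditions: CF3CO2H/CH2Cl2 (1:4), 0 → 20 °C
Reagents that add atoms: none
Why: Acidolysis of the tert-butyl ester (tert-butyl cation lost as 2-methylpropene); acetate and enone are stable to the acid, and the product is the target.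

**Compound list**
1 | ethyl 2-oxocyclohexane-1-carboxylate | CCOC(=O)C1CCCCC1=O | starting material
2 | ethyl (1R)-1-methyl-2-oxocyclohexane-1-carboxylate | CCOC(=O)[C@]1(C)CCCCC1=O | intermediate
3 | potassium (6R)-6-(ethoxycarbonyl)-6-methylcyclohex-1-en-1-olate (potassium enolate of 2, not isolated) | CCOC(=O)[C@]1(C)CCCC=C1[O-].[K+] | intermediate
4 | ethyl (1R)-1-methyl-2-[(trifluoromethanesulfonyl)oxy]cyclohex-2-ene-1-carboxylate | CCOC(=O)[C@]1(C)CCCC=C1OS(=O)(=O)C(F)(F)F | intermediate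
5 | ethyl (1R)-2-ethenyl-1-methylcyclohex-2-ene-1-carboxylate | CCOC(=O)[C@]1(C)CCCC=C1C=C | intermediate
6 | (2E)-2-methylbut-2-enal (tiglic aldehyde) | C/C=C(\C)C=O | starting material
7 | ethyl (1R,4aR,5R,6S)-5-formyl-1,5,6-trimethyl-1,2,3,4,4a,5,6,7-octahydronaphthalene-1-carboxylate | CCOC(=O)[C@]1(C)CCC[C@@H]2C1=CC[C@H](C)[C@@]2(C)C=O | intermediate
8 | ethyl (1R,4aS,5R,6S)-5-[(E)-2-iodoethenyl]-1,5,6-trimethyl-1,2,3,4,4a,5,6,7-octahydronaphthalene-1-carboxylate | CCOC(=O)[C@]1(C)CCC[C@@H]2C1=CC[C@H](C)[C@@]2(C)/C=C/I | intermediate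
9 | [(1R,4aS,5R,6S)-5-[(E)-2-iodoethenyl]-1,5,6-trimethyl-1,2,3,4,4a,5,6,7-octahydronaphthalen-1-yl]methanol | OC[C@]1(C)CCC[C@@H]2C1=CC[C@H](C)[C@@]2(C)/C=C/I | intermediate
10 | tert-butyl (2E)-but-2-enoate | C/C=C/C(=O)OC(C)(C)C | starting material
11 | tert-butyl (3S)-3-(4,4,5,5-tetramethyl-1,3,2-dioxaborolan-2-yl)butanoate | CC1(C)OB(OC1(C)C)[C@@H](C)CC(=O)OC(C)(C)C | intermediate
12 | dilithiated 9: (E)-alkenyllithium with lithium alkoxide at C18 (not isolated) | [Li]OC[C@]1(C)CCC[C@@H]2C1=CC[C@H](C)[C@@]2(C)/C=C/[Li] | intermediate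
13 | dilithium alkenyl(alkyl)pinacolatoborate complex of 12 and 11 (not isolated) | [Li+].[Li+].[O-]C[C@]1(C)CCC[C@@H]2C1=CC[C@H](C)[C@@]2(C)/C=C/[B-]1(OC(C)(C)C(C)(C)O1)[C@@H](C)CC(=O)OC(C)(C)C | intermediate
14 | β-iodoalkyl boronic ester from anti addition of iodine (C11) and the migrating C13 group (C12); both face isomers form and both eliminate to 15, one shown (not isolated) | OC[C@]1(C)CCC[C@@H]2C1=CC[C@H](C)[C@@]2(C)[C@@H](I)[C@H](B1OC(C)(C)C(C)(C)O1)[C@@H](C)CC(=O)OC(C)(C)C | intermediate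
15 | tert-butyl (3S,4Z)-5-[(1S,2S,5R,8aS)-5-(hydroxymethyl)-1,2,5-trimethyl-1,2,3,5,6,7,8,8a-octahydronaphthalen-1-yl]-3-methylpent-4-enoate | OC[C@]1(C)CCC[C@@H]2C1=CC[C@H](C)[C@@]2(C)/C=C\[C@@H](C)CC(=O)OC(C)(C)C | intermediate
16 | tert-butyl (3R)-5-[(1R,2S,5R,8aS)-5-(hydroxymethyl)-1,2,5-trimethyl-1,2,3,5,6,7,8,8a-octahydronaphthalen-1-yl]-3-methylpentanoate | OC[C@]1(C)CCC[C@@H]2C1=CC[C@H](C)[C@@]2(C)CC[C@@H](C)CC(=O)OC(C)(C)C | intermediate
17 | tert-butyl (3R)-5-[(1R,2S,5R,8aS)-5-(acetoxymethyl)-1,2,5-trimethyl-1,2,3,5,6,7,8,8a-octahydronaphthalen-1-yl]-3-methylpentanoate | CC(=O)OC[C@]1(C)CCC[C@@H]2C1=CC[C@H](C)[C@@]2(C)CC[C@@H](C)CC(=O)OC(C)(C)C | intermediate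
18 | tert-butyl (3R)-5-[(1S,2R,5R,8aS)-5-(acetoxymethyl)-1,2,5-trimethyl-3-oxo-1,2,3,5,6,7,8,8a-octahydronaphthalen-1-yl]-3-methylpentanoate | CC(=O)OC[C@]1(C)CCC[C@@H]2C1=CC(=O)[C@H](C)[C@@]2(C)CC[C@@H](C)CC(=O)OC(C)(C)C | intermediate
19 | (3R)-5-[(1S,2R,5R,8aS)-5-(acetoxymethyl)-1,2,5-trimethyl-3-oxo-1,2,3,5,6,7,8,8a-octahydronaphthalen-1-yl]-3-methylpentanoic acid | CC(=O)OC[C@]1(C)CCC[C@@H]2C1=CC(=O)[C@H](C)[C@@]2(C)CC[C@@H](C)CC(=O)O | target

**Step count**
Total: 12 steps. Longest linear sequence: 11 steps (steps 1–6 and 8–12); step 7 is a one-step side branch.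

**Three steps most likely to fail**

Step 8 is the riskiest. The alkenyllithium could attack or deprotonate the tert-butyl ester of 11 before it reaches boron. The lithium alkoxide could tie up the boronate. Iodine could also be consumed by iodoetherification of the C18 alcohol onto C5=C6. The fallback sets out from 9 and comes back at 16, and keeps the crotonate β-carbon as the nucleophile but moves the stereo-defining event. Suzuki–Miyaura coupling of 9 [Pd(PPh3)4, K3PO4, dioxane/H2O, 60 °C] with tert-butyl (2Z)-3-(4,4,5,5-tetramethyl-1,3,2-dioxaborolan-2-yl)but-2-enoate F1 gives tert-butyl (2E,4E)-5-[(1S,2S,5R,8aS)-5-(hydroxymethyl)-1,2,5-trimethyl-1,2,3,5,6,7,8,8a-octahydronaphthalen-1-yl]-3-methylpenta-2,4-dienoate F2. F1 is made from tert-butyl but-2-ynoate with B2pin2, CuCl, NaOt-Bu, 4,5-bis(diphenylphosphino)-9,9-dimethylxanthene and MeOH. Copper hydride 1,4-reduction of F2 [CuCl, NaOt-Bu, (S)-2,2'-bis(di-p-tolylphosphino)-1,1'-binaphthyl, polymethylhydrosiloxane, t-BuOH, toluene] then sets C13 under ligand control and gives tert-butyl (3S,4E)-5-[(1S,2S,5R,8aS)-5-(hydroxymethyl)-1,2,5-trimethyl-1,2,3,5,6,7,8,8a-octahydronaphthalen-1-yl]-3-methylpent-4-enoate F3. The hydrogenation of step 9 converts F3 into 16.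

Step 4 is second. Three selectivities must hold at once: ortho regiochemistry, exo mode, and attack on the diene face anti to the ester. Tiglic aldehyde is also a sluggish dienophile. The fallback sets out from 5 and comes back at 7, and replaces catalyst control by a covalently bound auxiliary. Diene 5 and (4S)-4-benzyl-3-[(2E)-2-methylbut-2-enoyl]-1,3-oxazolidin-2-one F4 (from the oxazolidinone and tigloyl chloride) react with Me2AlCl in CH2Cl2 at −30 °C. This gives ethyl (1R,4aR,5R,6S)-5-{[(4S)-4-benzyl-2-oxo-1,3-oxazolidin-3-yl]carbonyl}-1,5,6-trimethyl-1,2,3,4,4a,5,6,7-octahydronaphthalene-1-carboxylate F5. EtSLi in THF at 0 °C removes the auxiliary and gives ethyl (1R,4aR,5R,6S)-5-[(ethylsulfanyl)carbonyl]-1,5,6-trimethyl-1,2,3,4,4a,5,6,7-octahydronaphthalene-1-carboxylate F6. Et3SiH with Pd/C in acetone reduces the thioester F6 to aldehyde 7.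

Step 1 is third. Phase-transfer methylation of a small ethyl β-keto ester may give insufficient enantiomeric excess, and none of the early intermediates is crystalline. The fallback sets out from 1 and comes back at 2, and uses a stoichiometric chiral amine instead of an ion-pair catalyst. Condensation of 1 with tert-butyl L-valinate (benzene, azeotropic water removal) gives ethyl 2-{[(2S)-1-tert-butoxy-3-methyl-1-oxobutan-2-yl]amino}cyclohex-1-ene-1-carboxylate F7. Deprotonation with LiN(i-Pr)2 and methylation with MeI (toluene, hexamethylphosphoramide, −78 °C) gives ethyl (1R)-2-{[(2S)-1-tert-butoxy-3-methyl-1-oxobutan-2-yl]imino}-1-methylcyclohexane-1-carboxylate F8. Aqueous acetic acid hydrolyses F8 to 2.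

**Further compounds**
F1 | step 8 | tert-butyl (2Z)-3-(4,4,5,5-tetramethyl-1,3,2-dioxaborolan-2-yl)but-2-enoate | C/C(B1OC(C)(C)C(C)(C)O1)=C\C(=O)OC(C)(C)C
F2 | step 8 | tert-butyl (2E,4E)-5-[(1S,2S,5R,8aS)-5-(hydroxymethyl)-1,2,5-trimethyl-1,2,3,5,6,7,8,8a-octahydronaphthalen-1-yl]-3-methylpenta-2,4-dienoate | OC[C@]1(C)CCC[C@@H]2C1=CC[C@H](C)[C@@]2(C)/C=C/C(/C)=C/C(=O)OC(C)(C)C
F3 | step 8 | tert-butyl (3S,4E)-5-[(1S,2S,5R,8aS)-5-(hydroxymethyl)-1,2,5-trimethyl-1,2,3,5,6,7,8,8a-octahydronaphthalen-1-yl]-3-methylpent-4-enoate | OC[C@]1(C)CCC[C@@H]2C1=CC[C@H](C)[C@@]2(C)/C=C/[C@@H](C)CC(=O)OC(C)(C)C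
F4 | step 4 | (4S)-4-benzyl-3-[(2E)-2-methylbut-2-enoyl]-1,3-oxazolidin-2-one | C/C=C(\C)C(=O)N1[C@@H](Cc2ccccc2)COC1=O
F5 | step 4 | ethyl (1R,4aR,5R,6S)-5-{[(4S)-4-benzyl-2-oxo-1,3-oxazolidin-3-yl]carbonyl}-1,5,6-trimethyl-1,2,3,4,4a,5,6,7-octahydronaphthalene-1-carboxylate | CCOC(=O)[C@]1(C)CCC[C@@H]2C1=CC[C@H](C)[C@@]2(C)C(=O)N1[C@@H](Cc2ccccc2)COC1=O
F6 | step 4 | ethyl (1R,4aR,5R,6S)-5-[(ethylsulfanyl)carbonyl]-1,5,6-trimethyl-1,2,3,4,4a,5,6,7-octahydronaphthalene-1-carboxylate | CCOC(=O)[C@]1(C)CCC[C@@H]2C1=CC[C@H](C)[C@@]2(C)C(=O)SCC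
F7 | step 1 | ethyl 2-{[(2S)-1-tert-butoxy-3-methyl-1-oxobutan-2-yl]amino}cyclohex-1-ene-1-carboxylate | CCOC(=O)C1=C(N[C@@H](C(C)C)C(=O)OC(C)(C)C)CCCC1
F8 | step 1 | ethyl (1R)-2-{[(2S)-1-tert-butoxy-3-methyl-1-oxobutan-2-yl]imino}-1-methylcyclohexane-1-carboxylate | CCOC(=O)[C@]1(C)CCCCC1=N[C@@H](C(C)C)C(=O)OC(C)(C)C
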